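# Proposed total synthesis of CNP0232452.6 via a maleimide [5+2] photocycloaddition

## Structural features

The target has five rings. Pyrrole ring A (N21, C22, C11, C12, C13) shares N21–C22 with azepane ring B (C23 to C27) and C11–C22 with cyclohexane ring C (C3, C4, C10, C11, C22, C23). Ring C carries the cis-fused γ-lactone D (C4, O5, C6, C8, C10), and a second γ-lactone E (C14, C15, C16, C18, O20) sits on pyrrole carbon C13. Locants are those of the target SMILES read from left to right.

C3, C4, C10 and C23 are contiguous on ring C: the C3 ethyl group is trans to O5 and to C24, H4 and H10 are cis, and C24 lies on the face of O5. C8 adjoins C10, and H4, H10 and H8 share one face of ring D, so the C8 methyl group sits on the concave face next to C11. This is the less stable lactone epimer: enolate methylation would give the other one, and strong base endangers it. C14 and C16 (cis on ring E) are remote from the core and need their own control.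

The fragile groups are the electron-rich pyrrole (acid, oxidants), the C14–O20 bond (a pyrrolyl carbinol ester that ionises easily) and the enolisable C8–H and C16–H. The real difficulty is the C3/C4/C10/C23 array, because C23 stands next to a planar pyrrole carbon and nothing on the aromatic ring A can relay configuration to it, together with the contra-thermodynamic C8.

The key step uses the fact that ring B is a maleimide in disguise (N21, C24 to C27) that can be inserted across C22=C23 of a ring C cyclohexene. A two-carbon arm C12–C13 on C11 becomes ring A, and C11, still sp3 at that stage, passes configuration from C10 to C23 before aromatisation erases it.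

## Logic of the disconnections

**29 to 27 (through 28).** The O20–C18 acyl bond and the C14–H bond are cut. C16 then comes unchanged from a chiral-pool fragment and C14 is the carbonyl carbon of an aryl ketone, open to reagent-controlled reduction. Ring E is reduced to a keto acid side chain. The forward step must deliver hydride to one face of a deactivated 2-acylpyrrole and close the lactone without ionising the new C14–O bond.

**27 to 25 and 26.** The C13–C14 bond is cut. C13 is the only free α-position of the pyrrole, and one acylation brings in all of C14 to C18 with C16 in place. The forward step must open the anhydride at its methylene-side carbonyl and must not destroy the acid-sensitive pyrrole.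

**25 to 24.** Hydrogen is returned to C11, C12, C13 and C22. The saturated ring A gives back the two sp3 centres needed to relay configuration to C23. The forward dehydrogenation must stay within the five-membered ring.

**24 to 20 (through 23, 22, 21).** Sulfur, then oxygen, is restored at C24 and C27, and C25=C26 is reinstated. This reveals a seven-membered ene-dione. The forward steps must excise two carbonyl oxygens without touching lactone D and without epimerising C23, which is α to the C24 ketone.

**20 to 18 (key).** N21–C22 and C23–C24 are cut, so rings A and B vanish together. What remains is a bicyclic lactone with an imide on a two-carbon arm. The forward photoreaction must insert the alkene into the imide C–N bond on the arm face only.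

**18 to 16 and 17.** The N21–C13 bond is cut. The demand is neutral conditions, because C8 is now the labile epimer.

**16 to 14.** Only C8 is inverted. 14 is the stable epimer that the ring-forming chemistry delivers. The forward step needs a kinetic protonation from the convex face.

**14 to 12 (through 13).** C22–H goes back to a C22 sulfonate, and the C13 alcohol to an acid. The sulfonate keeps the ring alkene electron-poor while another alkene is cleaved. The forward reductions must spare lactone D.

**12 to 9 (through 11).** The O5–C6 bond is cut and C6 is rejoined to C13 as an alkene. The lactone carbonyl and the arm terminus are thus the two ends of one cyclohexene, and the cis C10/C11 pair and C8 become ring-fusion features of a bicycle. The forward cleavage must be chemoselective, and the C4 hydroxyl must capture C6 and not C13.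

**9 to 5 (through 8, 7, 6).** The C3–C2 bond and the sulfonate O–S bond are cut. A γ-oxygenated enone remains, whose conjugate addition sets ethyl trans to O5 while the enolate fixes the later alkene position. The demand is anti selectivity and clean enolate capture.

**5 to 3 (through 4).** The C4 carbinol goes back to a ketone and the C22 ketone to its ketal. The forward step is a 1,2-reduction from the convex face followed by ketal hydrolysis.

**3 to 1 and 2.** C10–C8 and C11–C12 are cut. This Diels–Alder disconnection sets C10, C11 and C8 in one step from two achiral materials. It needs ortho regiochemistry, endo addition and catalyst control of the enone face.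

**Routes set aside.** Two shorter-looking ways to 16 were rejected. A dissolving-metal reduction of an α-arylpropanoic acid would leave the side chain on an sp2 ring carbon, so no γ-lactonisation onto a ring alkene could follow. A later C23 ketone flanked by C3–H and the C4 acyloxy group would invite β-elimination and aromatisation.

## Other disconnections considered

**Alternative 1:** The cut is C3–C4 of ring C. Zerovalent palladium from Pd2(dba)3 and a chiral diphosphine would ionise the allylic carbonate of A1. The silyloxyfuran carbon C4 would then attack the inner allyl carbon C3 (six-membered closure) to give A2, with a vinyl group on C3 and ring D as a butenolide.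
- In its favour: rings A and B are at their final oxidation level from the start, so no carbonyl excision and no amine-to-pyrrole oxidation is needed. Here it is better than the chosen plan.
- Also in its favour: hydrogenating the butenolide from the face of H4 would place H10 and H8 cis to H4 directly, which is better than the chosen plan at C8.
- Against it: attack must occur at the inner allyl terminus and give the trans C3/C4 pair against or with the bias of the existing C23 centre. The tetrasubstituted, pyrrole-conjugated butenolide must then be hydrogenated on one face while the vinyl group is reduced. The C13 ester needs several steps to become ring E, where the chosen plan adds C14 to C18 in one acylation.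
- Comparison: both plans rely on one catalytic enantioselective step, and overall step economy is comparable.

**Alternative 2:** The cuts are C22–C11 and C13–C12, so rings A and C form together. Ac2O would cyclodehydrate the N-formyl amino acid A3 to a mesoionic oxazolium-5-olate. Its C22 and C13 termini add across the tethered ethynyl group, and loss of CO2 gives A4, which is identical with 25.
- In its favour: the pyrrole arrives directly, the step is thermal and scalable, and the tether fixes regiochemistry. On redox economy and on steps after the key step it is better than the chosen plan, since it would replace steps 11 to 16.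
- Against it: A3 needs C23, C3, C4, C10 and the labile C8 set on a flexible chain with no ring C to relay configuration. Münchnones without a substituent on the former formyl carbon are prone to self-condensation, and an unactivated terminal alkyne needs forcing conditions.
- Comparison: the chosen plan builds ring C first and lets a ring control the stereochemistry; this is its main structural advantage. The endgame from A4 is the same.

**Alternative 3:** The cut is C8–C10 of ring D. Rh2(5S-MEPY)4, a carboxamidate-bridged dimer of divalent rhodium, would decompose diazoacetate A5. The carbenoid carbon C8 would insert into the C10–H bond cis to the ester oxygen to give A6.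
- In its favour: catalytic, enantioselective insertion into cyclohexyl C–H bonds to give cis-fused γ-lactones is well established, and C10–H is activated by the adjacent pyrrole. In fixing C10 relative to C4 it is the equal of the chosen plan.
- Against it: the tertiary C3–H offers a second five-membered insertion, and the electron-rich pyrrole can trap the carbenoid. A6 lacks the C8 methyl group; enolate methylation would add it from the convex face and give the wrong epimer, so a kinetic protonation is still needed (two steps where the chosen plan needs one). The tricyclic pyrrole with C3, C4 and C23 must be made first, and the ester must still be turned into ring E.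
- Comparison: ring D formation is shorter than in the chosen plan, but the preparation of A5 and the endgame are longer.

Key step: step 11

Remarks on the chemistry:
- Labels C1 to C27 always mean the target locants; systematic names use their own numbering.
- Compounds 1, 2, 17 and 26 are taken as purchasable.
- In step 1 the antipode of the catalyst is chosen so that 3 and not its mirror image forms; both antipodes are available.

## Route

Step 1
Reactants: 1 4,4-dimethoxycyclohexa-2,5-dien-1-one; 2 (E)-penta-1,3-diene
Product: 3 (4aS,8R,8aR)-4,4-dimethoxy-8-methyl-4a,5,8,8a-tetrahydronaphthalen-1(4H)-one (cis-fused; methyl cis to the ketone carbon on the new ring)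
Conditions: (R)-o-tolyl-oxazaborolidine·HNTf2 (20 mol%), 2 (3 equiv), CH2Cl2, −78 → −40 °C
Reagents that add atoms: none
Why: Catalytic enantioselective Diels–Alder reaction of a quinone monoketal; the boron cation binds the ketone, the methyl-bearing diene terminus bonds to the α-carbon (ortho rule), so the ketone becomes C4 and the ketal C22. Endo addition gives the cis C10/C11 fusion and places the methyl cis to C4, and the catalyst selects the enone face and so the absolute configuration.

Step 2
Reactants: 3
Product: 5 (4S,4aR,5R,8aS)-4-hydroxy-5-methyl-4a,5,8,8a-tetrahydronaphthalen-1(4H)-one, via ketal alcohol 4 (not isolated)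
Conditions: NaBH4, CeCl3·7H2O, MeOH, −78 °C; then 0.5 M HCl, THF, 0 °C
Reagents that add atoms: water, O
Why: Luche 1,2-reduction from the convex face, the only open one because the cis ring and its methyl group cover the other, puts the C4 hydroxyl cis to C8. Mild acid then hydrolyses the allylic dimethyl ketal, which moves the enone carbonyl to C22 and makes C3 the β-carbon.

Step 3
Reactants: 5
Product: 6 triethylsilyl ether of 5 (C4–OSiEt3)
Conditions: Et3SiCl, imidazole, CH2Cl2, 0 °C
Reagents that add atoms: chlorotriethylsilane, CC[Si](Cl)(CC)CC
Why: Standard silylation of a secondary alcohol; the γ-silyloxy group is needed for anti-selective conjugate addition and comes off with dilute acid.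

Step 4
Reactants: 6
Product: 9 3-ethyl-4-hydroxy-5-methyl-3,4,4a,5,8,8a-hexahydronaphthalen-1-yl trifluoromethanesulfonate (ethyl trans to hydroxyl, hydroxyl cis to C8, cis-fused), via lithium enolate 7 (not isolated), via silyl ether triflate 8 (not isolated)
Conditions: Et2CuLi (from EtLi, CuBr·SMe2), Et2O/THF, −78 °C; N-(5-chloropyridin-2-yl)triflimide, −78 → 0 °C; then 1 M HCl, THF, 0 °C
Reagents that add atoms: lithium diethylcuprate, [Li+].CC[Cu-]CC; N-(5-chloropyridin-2-yl)-1,1,1-trifluoro-N-(trifluoromethylsulfonyl)methanesulfonamide, O=S(=O)(N(c1ccc(Cl)cn1)S(=O)(=O)C(F)(F)F)C(F)(F)F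
Why: Gilman conjugate addition to a γ-silyloxy cyclohexenone goes anti to the silyloxy group, here also the convex face, so ethyl enters trans to O5 at C3. O-sulfonylation of the regiodefined enolate fixes the later C22=C23 position as an electron-poor enol triflate, and the acid quench removes the silyl group.

Step 5
Reactants: 9
Product: 11 lactol aldehyde (C4–O5–C6 hemiacetal, C13 aldehyde; anomers at C6), via secondary ozonide 10 (not isolated)
Conditions: O3, CH2Cl2, −78 °C (Sudan Red 7B end point); PPh3, −78 °C → rt
Reagents that add atoms: ozone, [O-][O+]=O
Why: Ozonolysis takes the electron-rich cis-disubstituted alkene C6=C13 and leaves the electron-poor enol triflate. The C4 hydroxyl, cis to C8, traps the C6 aldehyde as a five-membered lactol and so tells the two termini apart.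

Step 6
Reactants: 11
Product: 12 lactone acid: 2-[7-ethyl-3-methyl-2-oxo-5-(trifluoromethylsulfonyloxy)-2,3,3a,4,7,7a-hexahydro-1-benzofuran-4-yl]acetic acid (3S epimer, methyl on the convex face)
Conditions: TEMPO (20 mol%), PhI(OAc)2 (2.5 equiv), MeCN/H2O (1:1), rt
Reagents that add atoms: water, O
Why: Oxoammonium oxidation turns the lactol into the γ-lactone and the aldehyde, through its hydrate, into the acid. Any equilibration α to C6 can only lead to the convex-methyl epimer that is already present.

Step 7
Reactants: 12
Product: 13 primary alcohol (C13–OH) of the lactone enol triflate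
Conditions: BH3·SMe2, THF, 0 °C → rt; MeOH
Reagents that add atoms: none
Why: Borane reduces a carboxylic acid much faster than a lactone and does not touch an enol triflate.

Step 8
Reactants: 13
Product: 14 (3S,3aS,4R,7R,7aS)-7-ethyl-4-(2-hydroxyethyl)-3-methyl-3a,4,7,7a-tetrahydro-1-benzofuran-2(3H)-one
Conditions: Pd(OAc)2 (5 mol%), PPh3, HCO2H, n-Bu3N, DMF, 60 °C
Reagents that add atoms: none
Why: Palladium-catalysed formate reduction of an enol triflate (oxidative addition, formate-to-hydride exchange, reductive elimination) gives the alkene at C22=C23 only.

Step 9
Reactants: 14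
Product: 16 (3R,3aS,4R,7R,7aS)-7-ethyl-4-(2-hydroxyethyl)-3-methyl-3a,4,7,7a-tetrahydro-1-benzofuran-2(3H)-one (C8 epimer of 14), via dilithium enolate alkoxide 15 (not isolated)
Conditions: LiN(iPr)2 (2.3 equiv), THF, −78 → −40 °C; then 2,6-di-tert-butyl-4-methylphenol, THF, −78 °C
Reagents that add atoms: none
Why: Lactone enolate formation followed by kinetic protonation; the proton enters from the convex face of ring D (the face of H4 and H10), because C11 and its arm cover the other face, and this pushes the methyl to the concave face as in the target. The hindered phenol protonates carbon directly and is too weak to relay the proton through the side-chain oxygen.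

Step 10
Reactants: 16; 17 maleimide
Product: 18 1-{2-[(3R,3aS,4R,7R,7aS)-7-ethyl-3-methyl-2-oxo-2,3,3a,4,7,7a-hexahydro-1-benzofuran-4-yl]ethyl}-1H-pyrrole-2,5-dione
Conditions: PPh3, DIAD, THF, −78 °C → rt
Reagents that add atoms: none
Why: Mitsunobu N-alkylation of an imide (pKa about 10) by a primary alcohol under neutral conditions; no stereocentre is involved and C8 is not exposed to base.

Step 11
Reactants: 18
Product: 20 tetracyclic pyrrolidine-fused azepine-2,5-dione with lactone D (C24 ketone, C27 lactam, C25=C26; H11, H22 and H23 cis), via azetidinium olate adduct 19 (not isolated)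
Conditions: hν (medium-pressure Hg lamp, Pyrex filter, λ > 290 nm), degassed MeCN (0.01 M), FEP flow reactor, rt
Reagents that add atoms: none
Why: Direct excitation of the maleimide chromophore, without sensitiser, lets the C24–N21 bond add across C22=C23 in a formal [2+2] sense to give the strained adduct 19, whose C24–N21 bond then breaks, so that C22 and C23 end up inserted between N21 and C24. The closest known reaction type is the intramolecular maleimide–alkene [5+2] photocycloaddition of N-(pent-4-enyl)-type imides, cyclohexenyl cases included, which gives pyrrolidine-fused azepine-2,5-diones. Ring A closes by attack of N21 on the proximal alkene carbon C22 through the three-atom tether C13–C12–C11 (five-membered, exo mode); ring B arises by ring expansion when C24 bonds to the distal carbon C23 (seven-membered). At C22 the short tether can reach only the face of ring C on which C12 stands, so rings A and C are cis-fused. At C23 the addition is suprafacial, so C24 enters on the face of N21, that is cis to C12, O5 and C8 and trans to the C3 ethyl group; C11 therefore controls both new centres. The step needs periselectivity for [5+2] over [2+2] addition of C25=C26 to the alkene; the latter is a triplet process and is held back by direct irradiation at high dilution with short residence time in flow. Regiochemistry follows from the tether length, and the ethyl group on the far face does not hinder the approach.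

Step 12
Reactants: 20
Product: 21 25,26-dihydro derivative of 20 (saturated keto lactam)
Conditions: H2 (1 atm), 10% Pd/C, EtOAc, rt
Reagents that add atoms: none
Why: Catalytic hydrogenation of the electron-poor ene-dione alkene; no new stereocentre forms and the neutral medium leaves C23 and C8 alone.

Step 13
Reactants: 21
Product: 22 C24 1,3-dithiolane of 21
Conditions: HSCH2CH2SH, BF3·OEt2, CH2Cl2, 0 °C → rt
Reagents that add atoms: ethane-1,2-dithiol, SCCS
Why: Lewis-acid dithioketalisation takes the ketone only; lactam and lactone carbonyls do not react under these conditions.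

Step 14
Reactants: 22
Product: 23 C27 thiolactam of 22
Conditions: Lawesson's reagent (0.6 equiv), toluene, 80 °C
Reagents that add atoms: Lawesson's reagent, COc1ccc(cc1)P1(=S)SP(=S)(S1)c1ccc(OC)cc1
Why: Thionation with Lawesson's reagent is much faster for a tertiary lactam than for a lactone, so lactone D is kept.

Step 15
Reactants: 23
Product: 24 tetracyclic amine (saturated rings A and B, lactone D; C24 and C27 as CH2)
Conditions: Raney nickel (W-2, washed neutral), EtOH, reflux
Reagents that add atoms: none
Why: Reductive desulfurisation (Mozingo type) replaces both the dithiolane and the thiocarbonyl by CH2 in one operation; neutral nickel avoids epimerisation at C8.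

Step 16
Reactants: 24
Product: 25 tetracyclic pyrrole lactone (rings A to D, C13 unsubstituted)
Conditions: activated MnO2 (excess), toluene, 80 °C
Reagents that add atoms: none
Why: MnO2 dehydrogenation of an N-alkylpyrrolidine to the pyrrole, a known oxidation of 1,2-disubstituted pyrrolidines that is driven by aromatisation. It removes the relay centres C11 and C22, and delocalisation of the nitrogen lone pair then protects the azepane α-position.

Step 17
Reactants: 25; 26 (S)-methylsuccinic anhydride
Product: 27 (2S)-2-methyl-4-oxo-4-(pyrrol-C13-yl)butanoic acid of the tetracycle (C14 ketone, C18 acid)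
Conditions: AlCl3, CH2Cl2, 0 °C; 1 M HCl work-up
Reagents that add atoms: none
Why: Friedel–Crafts acylation at the only free α-position of the pyrrole; the anhydride opens at the less hindered carbonyl next to CH2, so the methyl-bearing carbon stays α to the acid and keeps its configuration as C16.

Step 18
Reactants: 27
Product: 29 CNP0232452.6 (target), via hydroxy acid 28 (not isolated)
Conditions: RuCl(p-cymene)[(S,S)-TsDPEN] (2 mol%), HCO2H/Et3N (1:1), DMF, 40 °C; then PPTS (cat.), CH2Cl2, rt
Reagents that add atoms: none
Why: Asymmetric transfer hydrogenation of an aryl alkyl ketone; with the (S,S)-ligand hydride is delivered to the face that gives the S carbinol when the aryl group outranks the alkyl chain, as here at C14. The γ-hydroxy acid then lactonises to the cis-2,4-disubstituted ring E, which is also the more stable arrangement.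

## Compound list

1 | 4,4-dimethoxycyclohexa-2,5-dien-1-one | COC1(OC)C=CC(=O)C=C1 | starting material
2 | (E)-penta-1,3-diene | C/C=C/C=C | starting material
3 | (4aS,8R,8aR)-4,4-dimethoxy-8-methyl-4a,5,8,8a-tetrahydronaphthalen-1(4H)-one | O=C1C=CC(OC)(OC)[C@H]2CC=C[C@@H](C)[C@@H]12 | intermediate
4 | ketal alcohol (C4 carbinol of 3, hydroxyl cis to C8) | O[C@H]1C=CC(OC)(OC)[C@H]2CC=C[C@@H](C)[C@@H]12 | intermediate
5 | (4S,4aR,5R,8aS)-4-hydroxy-5-methyl-4a,5,8,8a-tetrahydronaphthalen-1(4H)-one | O[C@H]1C=CC(=O)[C@H]2CC=C[C@@H](C)[C@@H]12 | intermediate
6 | triethylsilyl ether of 5 | CC[Si](CC)(CC)O[C@H]1C=CC(=O)[C@H]2CC=C[C@@H](C)[C@@H]12 | intermediate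
7 | lithium enolate (C22–O–Li, C22=C23) of the C3-ethyl adduct | [Li+].CC[C@@H]1C=C([O-])[C@H]2CC=C[C@@H](C)[C@H]2[C@H]1O[Si](CC)(CC)CC | intermediate
8 | triethylsilyl ether of 9 | CC[C@@H]1C=C(OS(=O)(=O)C(F)(F)F)[C@H]2CC=C[C@@H](C)[C@H]2[C@H]1O[Si](CC)(CC)CC | intermediate
9 | 3-ethyl-4-hydroxy-5-methyl-3,4,4a,5,8,8a-hexahydronaphthalen-1-yl trifluoromethanesulfonate | CC[C@@H]1C=C(OS(=O)(=O)C(F)(F)F)[C@H]2CC=C[C@@H](C)[C@H]2[C@H]1O | intermediate
10 | secondary ozonide of 9 (1,2,4-trioxolane across C6/C13; ozonide carbons as formed) | CC[C@@H]1C=C(OS(=O)(=O)C(F)(F)F)[C@H]2CC3OOC(O3)[C@@H](C)[C@H]2[C@H]1O | intermediate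
11 | lactol aldehyde (C6 hemiacetal, anomers; C13 aldehyde) | CC[C@H]1[C@@H]2OC(O)[C@@H](C)[C@@H]2[C@H](CC=O)C(OS(=O)(=O)C(F)(F)F)=C1 | intermediate
12 | lactone acid with enol triflate (3S epimer) | CC[C@H]1[C@@H]2OC(=O)[C@@H](C)[C@@H]2[C@H](CC(=O)O)C(OS(=O)(=O)C(F)(F)F)=C1 | intermediate
13 | lactone alcohol with enol triflate (3S epimer) | CC[C@H]1[C@@H]2OC(=O)[C@@H](C)[C@@H]2[C@H](CCO)C(OS(=O)(=O)C(F)(F)F)=C1 | intermediate
14 | (3S,3aS,4R,7R,7aS)-7-ethyl-4-(2-hydroxyethyl)-3-methyl-3a,4,7,7a-tetrahydro-1-benzofuran-2(3H)-one | CC[C@H]1[C@@H]2OC(=O)[C@@H](C)[C@@H]2[C@H](CCO)C=C1 | intermediate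
15 | dilithium enolate alkoxide of 14 | [Li+].[Li+].CC[C@H]1[C@@H]2OC([O-])=C(C)[C@@H]2[C@H](CC[O-])C=C1 | intermediate
16 | (3R,3aS,4R,7R,7aS)-7-ethyl-4-(2-hydroxyethyl)-3-methyl-3a,4,7,7a-tetrahydro-1-benzofuran-2(3H)-one | CC[C@H]1[C@@H]2OC(=O)[C@H](C)[C@@H]2[C@H](CCO)C=C1 | intermediate
17 | maleimide (1H-pyrrole-2,5-dione) | O=C1C=CC(=O)N1 | starting material
18 | 1-{2-[(3R,3aS,4R,7R,7aS)-7-ethyl-3-methyl-2-oxo-2,3,3a,4,7,7a-hexahydro-1-benzofuran-4-yl]ethyl}-1H-pyrrole-2,5-dione | CC[C@H]1[C@@H]2OC(=O)[C@H](C)[C@@H]2[C@H](CCN3C(=O)C=CC3=O)C=C1 | intermediate
19 | azetidinium olate adduct (N21–C22–C23–C24 four-membered ring; N21 and C24 configuration as formed) | CC[C@H]1[C@@H]2OC(=O)[C@H](C)[C@@H]2[C@@H]2CC[N+]34[C@@H]2[C@@H]1C3([O-])C=CC4=O | intermediate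
20 | tetracyclic pyrrolidine-fused azepine-2,5-dione with lactone D | CC[C@H]1[C@@H]2OC(=O)[C@H](C)[C@@H]2[C@@H]2CCN3[C@@H]2[C@@H]1C(=O)C=CC3=O | intermediate
21 | 25,26-dihydro keto lactam | CC[C@H]1[C@@H]2OC(=O)[C@H](C)[C@@H]2[C@@H]2CCN3[C@@H]2[C@@H]1C(=O)CCC3=O | intermediate
22 | C24 1,3-dithiolane lactam | CC[C@H]1[C@@H]2OC(=O)[C@H](C)[C@@H]2[C@@H]2CCN3[C@@H]2[C@@H]1C1(CCC3=O)SCCS1 | intermediate
23 | C24 1,3-dithiolane C27 thiolactam | CC[C@H]1[C@@H]2OC(=O)[C@H](C)[C@@H]2[C@@H]2CCN3[C@@H]2[C@@H]1C1(CCC3=S)SCCS1 | intermediate
24 | tetracyclic amine with lactone D | CC[C@H]1[C@@H]2OC(=O)[C@H](C)[C@@H]2[C@@H]2CCN3[C@@H]2[C@@H]1CCCC3 | intermediate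
25 | tetracyclic pyrrole lactone (rings A to D) | CC[C@H]1[C@@H]2OC(=O)[C@H](C)[C@@H]2c2ccn3c2[C@@H]1CCCC3 | intermediate
26 | (S)-methylsuccinic anhydride | C[C@H]1CC(=O)OC1=O | starting material
27 | C13 keto acid (C14 ketone, 16S) | CC[C@H]1[C@@H]2OC(=O)[C@H](C)[C@@H]2c2cc(C(=O)C[C@H](C)C(=O)O)n3c2[C@@H]1CCCC3 | intermediate
28 | C14 hydroxy acid (14S,16S) | CC[C@H]1[C@@H]2OC(=O)[C@H](C)[C@@H]2c2cc([C@@H](O)C[C@H](C)C(=O)O)n3c2[C@@H]1CCCC3 | intermediate
29 | CNP0232452.6 | CC[C@H]1[C@@H]2OC(=O)[C@H](C)[C@@H]2c2cc([C@@H]3C[C@H](C)C(=O)O3)n3c2[C@@H]1CCCC3 | target

## Step count and least certain steps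

Total step count: 18. Longest linear sequence: 18 steps (from 1 and 2; 17 and 26 enter as purchased fragments).

**Step 11 (key step).** The excited maleimide may add its C25=C26 bond to the ring alkene in a [2+2] sense, the ene-dione product may photolyse further at high conversion, and light attenuation may stall the reaction on scale. Fallback, from 16 back to 21: Mitsunobu coupling of 16 with 3,4-dichloromaleimide would give the N-alkyl dichloromaleimide F1. Dichloromaleimides are the most dependable substrates for this ring expansion, and irradiation as in step 11 should give the dichloro azepinedione F2. Hydrogenation over Pd/C with Et3N would then remove both chlorines and saturate C25=C26 in one operation, giving 21.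

**Step 9.** Enolisation may be slow and incomplete, because H8 of 14 lies on the concave face. Protonation may also lose facial selectivity if the proton is passed on through the side-chain oxygen. Fallback, from 14 back to 16: soft enolisation with Me3SiOTf and Et3N, which removes H8 from the O-silylated lactone with a small base, would give the bis(trimethylsilyl) ketene acetal F3. Its protonolysis at low temperature (AcOH, THF/H2O, −20 °C) delivers the proton to the open convex face and also frees the primary alcohol, giving 16.

**Step 4.** The cuprate may add with incomplete anti selectivity or expel the γ-oxygen, and the aggregated enolate may be sulfonylated only in part. Fallback, from 6 back to 8: conjugate addition with an NH4Cl quench would give the silyl ether ketone F4, which can be purified and checked at C3. Kinetic deprotonation with KN(SiMe3)2 at −78 °C (the C23 methylene in preference to the tertiary C11–H) and N-phenyltriflimide would then give 8, which the acid treatment of step 4 converts into 9.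

**Step 16.** Oxidation may stop at a pyrroline, or go on at the azepane α-carbon C27 or at the pyrrole-adjacent C10 and C23 positions. Fallback, from 24 back to 25: mCPBA would give the N-oxide F5. Polonovski–Potier activation with (CF3CO)2O followed by base should form the ring-fusion iminium and then the enamine F6 (C11=C22), and DDQ would take this pyrroline to 25.

**Step 18.** The 2-acylpyrrole is a poor hydride acceptor, so the reduction may stall. The acidic medium may also ionise the new pyrrolyl C14–O bond and erode the configuration at C14. Fallback, from 27 back to 29: NaBH4 reduction of the sodium salt of 27 would give 28 together with its C14 epimer, the epimeric hydroxy acid F7. PPTS in toluene would lactonise both to 29 and the 14-epi lactone F8. Reversible ionisation at C14 under the same acid should enrich the more stable cis lactone 29, and F8 can be separated and resubmitted.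

**Step 1.** The diene may react sluggishly at the hindered β-carbon next to the ketal, and the enantioselectivity or its sense may fall short. Fallback, from 1 and 2 back to 5: an uncatalysed or BF3·OEt2-promoted cycloaddition would give racemic 3, that is 3 with its mirror image ent-3 F9. Step 2 on the racemate would give racemic 5 through 4 and the mirror-image ketal alcohol ent-4 F10, so that 5 is accompanied by ent-5 F11. Lipase-catalysed acylation with vinyl acetate would then convert the unwanted antipode into the acetate of ent-5 F12 and leave 5. Should the enzyme prefer 5, mild methanolysis of its acetate would return it.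

## Further compounds

F1 | step 11 | N-alkyl 3,4-dichloromaleimide analogue of 18 | CC[C@H]1[C@@H]2OC(=O)[C@H](C)[C@@H]2[C@H](CCN3C(=O)C(Cl)=C(Cl)C3=O)C=C1
F2 | step 11 | 25,26-dichloro analogue of 20 | CC[C@H]1[C@@H]2OC(=O)[C@H](C)[C@@H]2[C@@H]2CCN3[C@@H]2[C@@H]1C(=O)C(Cl)=C(Cl)C3=O
F3 | step 9 | bis(trimethylsilyl) ketene acetal of 14 | CC[C@H]1[C@@H]2OC(O[Si](C)(C)C)=C(C)[C@@H]2[C@H](CCO[Si](C)(C)C)C=C1
F4 | step 4 | silyl ether ketone (C22 ketone, C3 ethyl, C4–OSiEt3) | CC[C@@H]1CC(=O)[C@H]2CC=C[C@@H](C)[C@H]2[C@H]1O[Si](CC)(CC)CC
F5 | step 16 | N-oxide of 24 (configuration at nitrogen as formed) | CC[C@H]1[C@@H]2OC(=O)[C@H](C)[C@@H]2[C@@H]2CC[N+]3([O-])[C@@H]2[C@@H]1CCCC3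
F6 | step 16 | C11=C22 enamine (pyrroline) of the tetracycle | CC[C@H]1[C@@H]2OC(=O)[C@H](C)[C@@H]2C2=C3[C@@H]1CCCCN3CC2
F7 | step 18 | C14 epimer of 28 (14R,16S hydroxy acid) | CC[C@H]1[C@@H]2OC(=O)[C@H](C)[C@@H]2c2cc([C@H](O)C[C@H](C)C(=O)O)n3c2[C@@H]1CCCC3
F8 | step 18 | 14-epi lactone (C14 epimer of 29) | CC[C@H]1[C@@H]2OC(=O)[C@H](C)[C@@H]2c2cc([C@H]3C[C@H](C)C(=O)O3)n3c2[C@@H]1CCCC3
F9 | step 1 | ent-3 | O=C1C=CC(OC)(OC)[C@@H]2CC=C[C@H](C)[C@H]12
F10 | step 1 | ent-4 | O[C@@H]1C=CC(OC)(OC)[C@@H]2CC=C[C@H](C)[C@H]12
F11 | step 1 | ent-5 | O[C@@H]1C=CC(=O)[C@@H]2CC=C[C@H](C)[C@H]12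
F12 | step 1 | acetate of ent-5 | CC(=O)O[C@@H]1C=CC(=O)[C@@H]2CC=C[C@H](C)[C@H]12
A1 | alternative 1 | allylic carbonate silyloxyfuran (pyrroloazepine with C13 methyl ester) | COC(=O)c1cc(-c2coc(O[Si](C(C)C)(C(C)C)C(C)C)c2C)c2n1CCCC[C@@H]2/C=C/COC(=O)OC
A2 | alternative 1 | tetracyclic C3-vinyl butenolide with C13 methyl ester | C=C[C@H]1[C@@H]2OC(=O)C(C)=C2c2cc(C(=O)OC)n3c2[C@@H]1CCCC3
A3 | alternative 2 | N-formyl azepane-2-carboxylic acid with ethynyl lactone side chain | CC[C@@H]([C@@H]1OC(=O)[C@H](C)[C@@H]1C#C)[C@H]1CCCCN(C=O)C1C(=O)O
A4 | alternative 2 | tetracyclic pyrrole lactone (identical with 25) | CC[C@H]1[C@@H]2OC(=O)[C@H](C)[C@@H]2c2ccn3c2[C@@H]1CCCC3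
A5 | alternative 3 | C4 diazoacetate of the tricyclic pyrrole C13 methyl ester | CC[C@H]1[C@H](OC(=O)C=[N+]=[N-])Cc2cc(C(=O)OC)n3c2[C@@H]1CCCC3
A6 | alternative 3 | tetracyclic lactone without C8 methyl, C13 methyl ester | CC[C@H]1[C@@H]2OC(=O)C[C@@H]2c2cc(C(=O)OC)n3c2[C@@H]1CCCC3
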